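What is asked is how far the electrophile gets in the time given, and how the unbound nucleophile divides between free and protonated.

    electrophile + nucleophile → acid set free + product (k1 = 0.057 L mol⁻¹ s⁻¹)
    nucleophile + acid set free ⇌ idle adduct A, settled at all times (K2 = 720 L mol⁻¹)
    nucleophile + product ⇌ idle adduct B, settled at all times (K3 = 1700 L mol⁻¹)
    acid set free + free base ⇌ salt of the base (K4 = 9400 L mol⁻¹, k4 = 0.54 L mol⁻¹ s⁻¹)
    acid set free + scavenger → scavenged by-product (k5 = 0.023 L mol⁻¹ s⁻¹)
    nucleophile + acid set free ⇌ protonated nucleophile, settled at all times (K6 = 6500 L mol⁻¹)

electrophile 24 mM; nucleophile 21.6 mM; free base 48.0 mM; scavenger 19.2 mM; time 8.0 h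

- for product the idle adduct B is counted in
- for acid set free the idle adduct A is counted in
- run time (flask): 8.0 h

- part of the electrophile that has reacted at 8.0 h
- share of free nucleophile in free nucleophile and protonated nucleophile together, at 8.0 h

The nucleophile, charged at less than the electrophile, is the limiting reagent, and the binding constant of idle adduct B times the nucleophile charge is 37, far above one. This reckoning therefore takes idle adduct B as the resting state of unconsumed nucleophile and computes free nucleophile as a small correction.

Let a and b be the charges of electrophile and nucleophile, x the product made, k the rate constant of the main step and K the binding constant. Idle adduct B is then about b − x and unbound product about 2x − b, so [nucleophile] = (b − x)/(K(2x − b)) and dx/dt = k(a − x)(b − x)/(K(2x − b)). Time enters through one dimensionless number, N = 0.966, the stall number: the rate constant of the main step over the binding constant of idle adduct B, times the time. It holds no charge.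

The half-life of the electrophile by the main step at the charged concentrations, 0.16 h, is short against 8.0 h, so the integration starts at x = 10.8 mM and neglects the time taken to get there:

N = 11.0 ln([electrophile]/13.2 mM) − 9.00 ln(([electrophile] − 2.40 mM)/10.8 mM).

At 70.0% reacted the right side gives 0.631, and at 75.0% reacted it gives 1.21. Interpolation commits this reckoning to 72.9%.

One number is not enough for the second question. If free base takes up the acid as product forms, the share also needs the ratio of the two acid constants, 0.691, and comes to 71.6%.

The forecast gives 72% and 73%, on the ground that “the product ties up most of the remaining nucleophile as idle adduct B”; its first figure lies below this reckoning's, its second above.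

The flask gives 71.0% and 73.1%. Moved alone, the nucleophile charge shifts the reacted part in this flask by 5 points at 19.4 mM below and 24.0 mM above. The flask's own 71.0% put into the formula returns 0.721, against N of 0.966. The neighbour flask with 41 mM of electrophile has the same N and reaches 47.8%, and the formula refilled with that charge returns 0.810.

The numbers belong to no real substance; the run is a simulation.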